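Ring B (C5–C10, labdane numbering) is cut at C9–C10. The route exploits that C9 is the α-carbon of the C8 ketone while C10–C5–C6 is a latent allyl unit. A [3,3] shift can therefore join C9 to C10 once C6 carries an oxygen tied to C9 through one carbonyl carbon. The precursor is no carbocycle but a 6-(trimethylcyclohexenyl) β-keto-δ-lactone that already bears the whole side chain on C9. One decarboxylative Claisen ring contraction forms C9–C10, closes ring B, sets quaternary C10 by chirality transfer from C6, frees the C8 ketone and expels the tether as CO2. Conjugation of the alkene then sets C5 and C9.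

Key step: step 7

Remark on numbering: ring A = C1–C5 and C10; ring B = C5–C10; C20 = methyl on C10; side chain = C11–C16 (C15 = acid carbon, C16 = CH2OAc). The same numbers are used for these atoms in all precursors.

Assumption: the ligand antipode written in step 2 is taken to direct the dienolate to the Re face of 3. Should the sense be opposite, its mirror image is used.

Step 1
Reactants: 1 2,2,6-trimethyl-4H-1,3-dioxin-4-one
Product: 2 2,2-dimethyl-6-methylidene-4-(trimethylsilyloxy)-6H-1,3-dioxine (silyl dienolate)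
Conditions: LDA, THF, −78 °C; TMSCl, −78 °C to rt
Reagents that add atoms: chlorotrimethylsilane C[Si](C)(C)Cl
Why: Kinetic γ-deprotonation of the vinylogous ester followed by O-silylation (silyl dienol ether formation) gives the C7 nucleophile without forming a stereocentre.

Step 2
Reactants: 2 silyl dienolate; 3 β-cyclocitral (2,6,6-trimethylcyclohex-1-ene-1-carbaldehyde)
Product: 5 (R)-6-[2-hydroxy-2-(2,6,6-trimethylcyclohex-1-en-1-yl)ethyl]-2,2-dimethyl-4H-1,3-dioxin-4-one, via silyl ether 4 (not isolated)
Conditions: Cu(OTf)2 (5 mol %), (S)-Tol-BINAP (5.5 mol %), Bu4N[Ph3SiF2] (10 mol %), THF, −78 to −40 °C; then 1 M HCl, THF, 0 °C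
Reagents that add atoms: none
Why: In this catalytic enantioselective vinylogous Mukaiyama aldol addition the chiral copper dienolate should attack through its γ-carbon (C7) on the Re face of the aldehyde and set C6 as R.

Step 3
Reactants: 5 (R)-δ-hydroxy dioxinone
Product: 7 (6R)-4-hydroxy-6-(2,6,6-trimethylcyclohex-1-en-1-yl)-5,6-dihydro-2H-pyran-2-one (enol form of the β-keto-δ-lactone), via acylketene 6 (not isolated)
Conditions: toluene (0.02 M), 110 °C, 30 min
Reagents that add atoms: none
Why: Retro-hetero-Diels–Alder loss of acetone gives an acylketene that the δ-hydroxyl group traps intramolecularly to the six-membered lactone under neutral conditions, leaving C6 untouched.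

Step 4
Reactants: 8 but-2-yne-1,4-diyl diacetate
Product: 9 1,4-diacetoxybutan-2-one
Conditions: Ph3PAuCl (2 mol %), AgSbF6 (2 mol %), H2O (3 equiv), 1,4-dioxane, 40 °C
Reagents that add atoms: water O
Why: Gold-catalysed alkyne hydration of a symmetrical internal alkyne can give only this ketone.

Step 5
Reactants: 7 (6R)-β-keto-δ-lactone; 9 1,4-diacetoxybutan-2-one
Product: 11 (6R)-3-(4-acetoxy-3-oxobutyl)-4-hydroxy-6-(2,6,6-trimethylcyclohex-1-en-1-yl)-5,6-dihydro-2H-pyran-2-one, via 1-acetoxybut-3-en-2-one 10 (not isolated)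
Conditions: Et3N (2.2 equiv), CH2Cl2, 0 °C to rt; aq. citric acid
Reagents that add atoms: none
Why: Et3N eliminates the β-acetoxy group of 9 to the vinyl ketone, which the soft C9 carbon of the cyclic 1,3-dicarbonyl takes up by Michael addition (C-alkylation), building C9–C11.

Step 6
Reactants: 11 Michael adduct
Product: 12 tert-butyl (E)-3-(acetoxymethyl)-5-[(6R)-4-hydroxy-2-oxo-6-(2,6,6-trimethylcyclohex-1-en-1-yl)-5,6-dihydro-2H-pyran-3-yl]pent-2-enoate
Conditions: DBU (1.05 equiv), Ph3P=CHCO2t-Bu (1.3 equiv), MeCN, 50 °C; aq. citric acid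
Reagents that add atoms: tert-butyl (triphenylphosphoranylidene)acetate CC(C)(C)OC(=O)C=P(c1ccccc1)(c1ccccc1)c1ccccc1
Why: In this Wittig olefination the acidic enol is parked as its DBU salt so that the stabilised ylide reacts only with the activated α-acetoxy ketone C13, and α-oxygenated ketones should place the CH2OAc group trans to the ester (E).

Step 7
Reactants: 12 side-chain-bearing (6R)-β-keto-δ-lactone
Product: 16 tert-butyl (E)-3-(acetoxymethyl)-5-[(1S,8aS)-5,5,8a-trimethyl-2-oxo-1,2,3,5,6,7,8,8a-octahydronaphthalen-1-yl]pent-2-enoate (β,γ-enone with C5=C6), via silyl ketene acetal 13 (not isolated), via silyl ester 14 (not isolated), via silyl enol ether 15 (not isolated)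
Conditions: BSA (3 equiv), KOAc (0.1 equiv), toluene, 110–130 °C, sealed tube; then 1 M HCl, THF, 0 °C
Reagents that add atoms: none
Why: Proposed new method: BSA silylates the vinylogous acid 12, and its minor 2-silyloxy tautomer 13, kept in equilibrium by acetate, is a cyclic allyl ketene acetal (C9=C–O–C6–C5=C10) that should undergo a suprafacial [3,3] shift to silyl ester 14, which loses CO2 after acetate-induced desilylation and is re-silylated to enol ether 15, hydrolysed to 16 on work-up. The closest known reaction types are the Carroll rearrangement of allyl β-keto esters, the BSA/KOAc decarboxylative Claisen rearrangement of stabilised allyl esters and the Ireland–Claisen ring contraction of 6-alkenyl δ-lactones to cyclohexenecarboxylic acids; new are their merger on a β-keto-δ-lactone and the union of two fully substituted carbons. Ring B closes by C9–C10 bond formation (six-membered carbocycle, both allyl carbons C5 and C10 in the ring) through the only geometry the lactone allows, a boat-like bicyclo[2.2.2]-type transition state, while the lactone opens at C6–O. C10 is controlled by 1,3-chirality transfer: in the 6R lactone the C6–O bond lies on the face of C5=C10 to which C9 is delivered, so that the methyl group is pushed to the opposite face, and C9 is set by protonation of 15 anti to this methyl group and remains correctable by enolisation. The step needs the [3,3] shift to outrun opening of the β-acyloxy ketone (E1cB at C7 or ionisation of the allylic C6–O bond) to the acyclic dienone, which is secured by complete enolisation towards C9, the neutral silylating medium and the apolar solvent; regiochemistry is not at issue because C6–C5=C10 is the only allyl unit on the ester oxygen.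

Step 8
Reactants: 16 β,γ-enone
Product: 17 tert-butyl (E)-3-(acetoxymethyl)-5-[(1S,4aR,8aR)-5,5,8a-trimethyl-2-oxo-1,2,4a,5,6,7,8,8a-octahydronaphthalen-1-yl]pent-2-enoate
Conditions: DBU (0.2 equiv), CH2Cl2, rt
Reagents that add atoms: none
Why: Base-catalysed conjugation through the linear dienolate should protonate C5 anti to the axial C10 methyl group (trans ring fusion) while C9 equilibrates to the equatorial side chain.

Step 9
Reactants: 17 conjugated enone tert-butyl ester
Product: 18 (E)-3-(acetoxymethyl)-5-[(1S,4aR,8aR)-5,5,8a-trimethyl-2-oxo-1,2,4a,5,6,7,8,8a-octahydronaphthalen-1-yl]pent-2-enoic acid (target; 5R,9S,10R in labdane numbering)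
Conditions: TFA/CH2Cl2 1:4, 0 °C to rt
Reagents that add atoms: none
Why: Acidolysis of the tert-butyl ester (loss of isobutene) should leave the acetate, the enone, the E alkene and all three stereocentres untouched.

Compound list
1 | 2,2,6-trimethyl-4H-1,3-dioxin-4-one | CC1=CC(=O)OC(C)(C)O1 | starting material
2 | 2,2-dimethyl-6-methylidene-4-(trimethylsilyloxy)-6H-1,3-dioxine | C=C1C=C(O[Si](C)(C)C)OC(C)(C)O1 | intermediate
3 | β-cyclocitral | O=CC1=C(C)CCCC1(C)C | starting material
4 | O-trimethylsilyl ether of 5 (R at C6) | CC1(C)OC(=O)C=C(C[C@@H](O[Si](C)(C)C)C2=C(C)CCCC2(C)C)O1 | intermediate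
5 | (R)-6-[2-hydroxy-2-(2,6,6-trimethylcyclohex-1-en-1-yl)ethyl]-2,2-dimethyl-4H-1,3-dioxin-4-one | CC1(C)OC(=O)C=C(C[C@@H](O)C2=C(C)CCCC2(C)C)O1 | intermediate
6 | (R)-5-hydroxy-3-oxo-5-(2,6,6-trimethylcyclohex-1-en-1-yl)pent-1-en-1-one (acylketene) | O=C=CC(=O)C[C@@H](O)C1=C(C)CCCC1(C)C | intermediate
7 | (6R)-4-hydroxy-6-(2,6,6-trimethylcyclohex-1-en-1-yl)-5,6-dihydro-2H-pyran-2-one | O=C1C=C(O)C[C@@H](O1)C2=C(C)CCCC2(C)C | intermediate
8 | but-2-yne-1,4-diyl diacetate | CC(=O)OCC#CCOC(C)=O | starting material
9 | 1,4-diacetoxybutan-2-one | CC(=O)OCCC(=O)COC(C)=O | intermediate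
10 | 1-acetoxybut-3-en-2-one | C=CC(=O)COC(C)=O | intermediate
11 | (6R)-3-(4-acetoxy-3-oxobutyl)-4-hydroxy-6-(2,6,6-trimethylcyclohex-1-en-1-yl)-5,6-dihydro-2H-pyran-2-one | CC(=O)OCC(=O)CCC1=C(O)C[C@@H](OC1=O)C2=C(C)CCCC2(C)C | intermediate
12 | tert-butyl (E)-3-(acetoxymethyl)-5-[(6R)-4-hydroxy-2-oxo-6-(2,6,6-trimethylcyclohex-1-en-1-yl)-5,6-dihydro-2H-pyran-3-yl]pent-2-enoate | CC(=O)OC/C(=C/C(=O)OC(C)(C)C)CCC1=C(O)C[C@@H](OC1=O)C2=C(C)CCCC2(C)C | intermediate
13 | 2-(trimethylsilyloxy)-4-oxo tautomer of silylated 12 (cyclic silyl ketene acetal, 6R) | CC(=O)OC/C(=C/C(=O)OC(C)(C)C)CCC1=C(O[Si](C)(C)C)O[C@H](CC1=O)C2=C(C)CCCC2(C)C | intermediate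
14 | trimethylsilyl ester of the ring-contracted β-keto acid (9R,10R; carboxyl on C9 anti to C20) | CC(=O)OC/C(=C/C(=O)OC(C)(C)C)CC[C@]1(C(=O)O[Si](C)(C)C)C(=O)CC=C2C(C)(C)CCC[C@@]12C | intermediate
15 | C8/C9 trimethylsilyl enol ether of 16 (10R) | CC(=O)OC/C(=C/C(=O)OC(C)(C)C)CCC1=C(O[Si](C)(C)C)CC=C2C(C)(C)CCC[C@@]12C | intermediate
16 | tert-butyl (E)-3-(acetoxymethyl)-5-[(1S,8aS)-5,5,8a-trimethyl-2-oxo-1,2,3,5,6,7,8,8a-octahydronaphthalen-1-yl]pent-2-enoate | CC(=O)OC/C(=C/C(=O)OC(C)(C)C)CC[C@@H]1C(=O)CC=C2C(C)(C)CCC[C@@]12C | intermediate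
17 | tert-butyl (E)-3-(acetoxymethyl)-5-[(1S,4aR,8aR)-5,5,8a-trimethyl-2-oxo-1,2,4a,5,6,7,8,8a-octahydronaphthalen-1-yl]pent-2-enoate | CC(=O)OC/C(=C/C(=O)OC(C)(C)C)CC[C@@H]1C(=O)C=C[C@@H]2C(C)(C)CCC[C@@]12C | intermediate
18 | (E)-3-(acetoxymethyl)-5-[(1S,4aR,8aR)-5,5,8a-trimethyl-2-oxo-1,2,4a,5,6,7,8,8a-octahydronaphthalen-1-yl]pent-2-enoic acid | CC(=O)OC/C(=C/C(=O)O)CC[C@@H]1C(=O)C=C[C@@H]2C(C)(C)CCC[C@@]12C | target

Total step count: 9. Longest linear sequence: 8 (steps 1, 2, 3, 5, 6, 7, 8, 9).

Steps most likely to fail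

Step 7. Bond formation between two fully substituted carbons through a boat-like transition state may be slower than opening of the β-acyloxy ketone by elimination or ionisation, and the stereochemical information at C6 would then be lost. The fallback sets out from 12 and comes back at 16. It replaces the pericyclic step by a metal-catalysed ionic one, the decarboxylative allylic alkylation of an allyl β-keto ester (Pd2(dba)3, PPh3, THF, 60 °C).
- Zerovalent palladium ionises the allylic C6–O bond with inversion, and the β-keto carboxylate loses CO2.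
- The C9 enolate attacks anti to the metal at C10, the only allyl terminus that gives a six-membered ring.
- The double inversion should give the same configuration at C10.
- This fallback makes no compound outside the list (F0).

Step 2. The doubly flanked, twisted enal may react sluggishly and with poor facial selectivity. The fallback sets out from 3 and comes back at 7, and it swaps catalyst control for a stoichiometric chiral acetate enolate.
- Doubly deprotonated (R)-2-hydroxy-1,2,2-triphenylethyl acetate (LDA, THF; MgBr2; −100 °C) adds to 3.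
- This gives the (R)-2-hydroxy-1,2,2-triphenylethyl (R)-3-hydroxy-3-(2,6,6-trimethylcyclohex-1-en-1-yl)propanoate F1, which is purified as a single diastereomer by crystallisation.
- Claisen condensation with excess lithium enolate of tert-butyl acetate (THF, −40 to −10 °C) gives tert-butyl (R)-5-hydroxy-3-oxo-5-(2,6,6-trimethylcyclohex-1-en-1-yl)pentanoate F2.
- Heating F2 in toluene at 110 °C gives acylketene 6 and hence lactone 7.

Step 6. The olefination may show poor E/Z control, and the ylide may be partly quenched by the acidic enol. The fallback sets out from 7 and comes back at 12, and it fixes the alkene geometry on a small fragment before a stereoretentive coupling.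
- Michael addition of 7 to N-acryloyloxyphthalimide (Et3N, CH2Cl2) gives the 1,3-dioxoisoindolin-2-yl 3-[(6R)-4-hydroxy-2-oxo-6-(2,6,6-trimethylcyclohex-1-en-1-yl)-5,6-dihydro-2H-pyran-3-yl]propanoate F3.
- Separately, tert-butyl propiolate (LDA, THF, −78 °C; paraformaldehyde) gives tert-butyl 4-hydroxybut-2-ynoate F4.
- Anti-hydroiodination of F4 (NaI, AcOH, 70 °C) gives tert-butyl (Z)-4-hydroxy-3-iodobut-2-enoate F5.
- Acetylation of F5 (Ac2O, pyridine) gives tert-butyl (Z)-4-acetoxy-3-iodobut-2-enoate F6.
- Nickel-catalysed reductive cross-electrophile coupling of F3 and F6 (NiBr2(dme), 4,4'-di-tert-butyl-2,2'-bipyridine, Zn, DMA, rt) forms C12–C13 with loss of CO2 and retention of the alkene geometry, giving 12.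

Further compounds
F0 | step 7 | none | none
F1 | step 2 | (R)-2-hydroxy-1,2,2-triphenylethyl (R)-3-hydroxy-3-(2,6,6-trimethylcyclohex-1-en-1-yl)propanoate | O=C(C[C@@H](O)C1=C(C)CCCC1(C)C)O[C@H](c1ccccc1)C(O)(c1ccccc1)c1ccccc1
F2 | step 2 | tert-butyl (R)-5-hydroxy-3-oxo-5-(2,6,6-trimethylcyclohex-1-en-1-yl)pentanoate | CC(C)(C)OC(=O)CC(=O)C[C@@H](O)C1=C(C)CCCC1(C)C
F3 | step 6 | 1,3-dioxoisoindolin-2-yl 3-[(6R)-4-hydroxy-2-oxo-6-(2,6,6-trimethylcyclohex-1-en-1-yl)-5,6-dihydro-2H-pyran-3-yl]propanoate | O=C(CCC1=C(O)C[C@@H](OC1=O)C2=C(C)CCCC2(C)C)ON3C(=O)c4ccccc4C3=O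
F4 | step 6 | tert-butyl 4-hydroxybut-2-ynoate | OCC#CC(=O)OC(C)(C)C
F5 | step 6 | tert-butyl (Z)-4-hydroxy-3-iodobut-2-enoate | OC/C(I)=C/C(=O)OC(C)(C)C
F6 | step 6 | tert-butyl (Z)-4-acetoxy-3-iodobut-2-enoate | CC(=O)OC/C(I)=C/C(=O)OC(C)(C)C
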